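A direct plan would close the oxolane across C3–C4 by a radical cyclisation. Racemic aryl vinyl carbinol A1 would be resolved by Sharpless kinetic epoxidation to epoxy alcohol A2, O-propargylated to ether A3 and cyclised with Cp2TiCl (trivalent titanium) to the 4-benzylidene oxolane A4. Osmylation to triol A5, acetylation and hydrogenolysis would finish the route.
Its weakest steps would be:
- The kinetic resolution that gives A2: it would discard at least half of A1 and would install an oxirane stereocentre that the radical step erases.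
- The dihydroxylation of A4: the quaternary carbinol C4 would depend on a small facial bias of an exocyclic alkene, and the extra benzylic hydroxyl of A5 would exist only to be acetylated and reduced away.
- The last hydrogenolysis: it would have to cut two benzyl ethers and a benzylic acetate while sparing the ring bond O1–C2, itself a benzylic ether para to a phenol.

**Retrosynthetic overview** (oxolane numbering: O1, C2 with ring A, C3 with CH2OAc, C4 with OH and CH2–ring B, C5)
- Key cut O1–C2: C2 is a benzylic ether carbon para to the phenolic OH of ring A, so it is the alcohol adduct of a p-quinone methide. This leads back to the acyclic phenol triol 12, in which C2 is a plain CH2, and the only ring is closed last by a dehydrogenative 5-exo etherification that also sets C2.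
- The chain C5–C4(OH)–C3–CH2OAc of 12 is the skeleton and hydroxyl of (S)-malic acid at the alcohol oxidation level (malate C1, C2, C3, C4 become C5, C4, C3 and the acetoxymethyl carbon). The two guaiacylmethyl groups are attached by enolate alkylations at malate C3 and then C2, so no C3–C4 bond is made.
- The design avoids the weak steps as follows: the chiral pool replaces the resolution; the C4 oxygen is malate's own and its benzyl group arrives as CH2, so there is no dihydroxylation and no benzylic deoxygenation; the only hydrogenolysis comes before the ring exists; and the acetate is put on last by a lipase.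

Key step: step 10

Remark on the chemistry: bromide 6 is taken as a purchasable reagent (otherwise one step from the commercial benzyl alcohol).

Step 1
Reactants: 1 vanillin
Product: 2 3-methoxy-4-[(triisopropylsilyl)oxy]benzaldehyde
Conditions: i-Pr3SiCl (1.1 equiv), imidazole (2.2 equiv), DMF, rt
Reagents that add atoms: chlorotriisopropylsilane, CC(C)[Si](Cl)(C(C)C)C(C)C
Why: Silylation of the phenol through the N-silylimidazolium ion should give the bulky aryl silyl ether that masks ring B until the penultimate step, and no stereocentre is involved.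

Step 2
Reactants: 2 3-methoxy-4-[(triisopropylsilyl)oxy]benzaldehyde
Product: 3 {3-methoxy-4-[(triisopropylsilyl)oxy]phenyl}methanol
Conditions: NaBH4 (0.6 equiv), MeOH–THF, 0 °C
Reagents that add atoms: none
Why: Borohydride reduction of the aryl aldehyde should give the benzylic alcohol while the hindered aryl silyl ether stays intact.

Step 3
Reactants: 3 {3-methoxy-4-[(triisopropylsilyl)oxy]phenyl}methanol
Product: 4 [4-(bromomethyl)-2-methoxyphenoxy]triisopropylsilane (ring B bromide)
Conditions: PBr3 (0.4 equiv), pyridine (cat.), Et2O, 0 °C; used at once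
Reagents that add atoms: phosphorus tribromide, BrP(Br)Br
Why: Bromination of the primary benzylic alcohol through its phosphite ester (SN2) should give the reactive bromide, which is not stored.

Step 4
Reactants: 5 diethyl (S)-malate; 6 1-(benzyloxy)-4-(bromomethyl)-2-methoxybenzene (ring A bromide)
Product: 7 diethyl (2S,3R)-3-[4-(benzyloxy)-3-methoxybenzyl]malate (anti; C2 is the carbinol carbon)
Conditions: LiN(SiMe3)2 (2.2 equiv), THF, −78 to −20 °C; then 6, −78 to −10 °C; aq. NH4Cl
Reagents that add atoms: none
Why: In this Fráter–Seebach alkylation the dilithium alkoxide–enolate is held in a lithium chelate and the bromide should attack malate C3 (later oxolane C3) on the face opposite the C1 ester group, which gives the anti (2S,3R) diester, with the minor syn isomer removed by chromatography.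

Step 5
Reactants: 7 diethyl (2S,3R)-3-[4-(benzyloxy)-3-methoxybenzyl]malate
Product: 8 (2S,3R)-3-[4-(benzyloxy)-3-methoxybenzyl]malic acid
Conditions: LiOH·H2O (4 equiv), THF–H2O, 0 °C to rt; then 1 M HCl to pH 2
Reagents that add atoms: lithium hydroxide, [Li+].[OH-]
Why: Saponification of both esters should give the free α-hydroxy diacid needed for acetal formation, and the dicarboxylate is not prone to epimerisation at C3 under these mild conditions.

Step 6
Reactants: 8 (2S,3R)-3-[4-(benzyloxy)-3-methoxybenzyl]malic acid
Product: 9 (2R)-3-[4-(benzyloxy)-3-methoxyphenyl]-2-[(2S,4S)-2-tert-butyl-5-oxo-1,3-dioxolan-4-yl]propanoic acid (cis acetal)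
Conditions: t-BuCHO (3 equiv), TsOH·H2O (5 mol%), H2SO4 (trace), pentane–CH2Cl2, reflux, water separator
Reagents that add atoms: 2,2-dimethylpropanal (pivalaldehyde), CC(C)(C)C=O
Why: Acid-catalysed acetalisation of the α-hydroxy acid (Seebach dioxolanone formation) should close the five-membered dioxolanone in preference to the six-membered acetal of the β-carboxyl group, and under equilibrating conditions the new acetal centre is set cis to the C4 substituent, the cis isomer being purified by crystallisation.

Step 7
Reactants: 9 (2R)-3-[4-(benzyloxy)-3-methoxyphenyl]-2-[(2S,4S)-2-tert-butyl-5-oxo-1,3-dioxolan-4-yl]propanoic acid; 4 [4-(bromomethyl)-2-methoxyphenoxy]triisopropylsilane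
Product: 10 (2R)-3-[4-(benzyloxy)-3-methoxyphenyl]-2-[(2S,4S)-2-tert-butyl-4-({3-methoxy-4-[(triisopropylsilyl)oxy]phenyl}methyl)-5-oxo-1,3-dioxolan-4-yl]propanoic acid
Conditions: LiN(SiMe3)2 (2.2 equiv), THF–DMPU, −78 °C; then 4, −78 to −40 °C; aq. citric acid
Reagents that add atoms: none
Why: In this Seebach alkylation with self-regeneration of the stereocentre the first equivalent of base forms the carboxylate (whose α-hydrogen this amide cannot remove), the second removes H4 of the dioxolanone, and the bromide should enter the planar enolate trans to the tert-butyl group, which builds the quaternary carbon (later oxolane C4) with overall retention of the malate configuration.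

Step 8
Reactants: 10 (2R)-3-[4-(benzyloxy)-3-methoxyphenyl]-2-[(2S,4S)-2-tert-butyl-4-({3-methoxy-4-[(triisopropylsilyl)oxy]phenyl}methyl)-5-oxo-1,3-dioxolan-4-yl]propanoic acid
Product: 11 (2S,3S)-3-{[4-(benzyloxy)-3-methoxyphenyl]methyl}-2-({3-methoxy-4-[(triisopropylsilyl)oxy]phenyl}methyl)butane-1,2,4-triol
Conditions: LiAlH4 (5 equiv), THF, 0 to 40 °C; Fieser work-up
Reagents that add atoms: none
Why: Hydride reduction should open the dioxolanone at its carbonyl (the released pivalaldehyde is reduced to 2,2-dimethylpropan-1-ol) and reduce the lithium carboxylate, which turns C5 and the later acetoxymethyl carbon into CH2OH and cannot epimerise either stereocentre.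

Step 9
Reactants: 11 (2S,3S)-3-{[4-(benzyloxy)-3-methoxyphenyl]methyl}-2-({3-methoxy-4-[(triisopropylsilyl)oxy]phenyl}methyl)butane-1,2,4-triol
Product: 12 (2S,3S)-3-[(4-hydroxy-3-methoxyphenyl)methyl]-2-({3-methoxy-4-[(triisopropylsilyl)oxy]phenyl}methyl)butane-1,2,4-triol
Conditions: H2 (1 atm), Pd/C (10 wt% Pd), EtOAc–EtOH, rt
Reagents that add atoms: none
Why: Hydrogenolysis of the aryl benzyl ether should free the phenol of ring A alone, because at this acyclic stage the protecting group is the only benzylic C–O bond and the aryl silyl ether is inert.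

Step 10
Reactants: 12 (2S,3S)-3-[(4-hydroxy-3-methoxyphenyl)methyl]-2-({3-methoxy-4-[(triisopropylsilyl)oxy]phenyl}methyl)butane-1,2,4-triol
Product: 14 [(2S,3R,4S)-4-hydroxy-2-(4-hydroxy-3-methoxyphenyl)-4-({3-methoxy-4-[(triisopropylsilyl)oxy]phenyl}methyl)oxolan-3-yl]methanol, via quinone methide 13 (not isolated)
Conditions: DDQ (1.0 equiv, in portions), 4 Å MS, dry 1,4-dioxane, 15 °C to rt; then aq. NaHCO3
Reagents that add atoms: none
Why: DDQ should dehydrogenate the only free phenol (quinone dehydrogenation of a 4-alkylphenol, a net hydride loss from the benzylic CH2 of ring A) to the p-quinone methide 13, and the primary hydroxyl on the C4 branch then adds to its terminus in an intramolecular 1,6-oxa-Michael addition that restores the aromatic ring and forms the O1–C2 bond. The closest known reaction types are the DDQ oxidation of 4-alkyl-2-methoxyphenols in alcohols to benzylic ethers and the closure of lignan quinone methides to 2-aryloxolanes. The oxolane closes in the 5-exo-trig mode, whereas the other two hydroxyls could only give oxetanes and ring B could only give a six-membered carbocycle by a slower Friedel–Crafts path. The new stereocentre C2 is controlled by C3: allylic 1,3-strain holds H3 in the plane of the quinone methide, so the tethered oxygen attacks the face anti to the hydroxymethyl group and the aryl group ends trans to it, and because the p-hydroxybenzyl ether can reopen to 13 under the weakly acidic hydroquinone, any cis isomer should drain to the more stable 2,3-trans oxolane. Site selectivity (the CH2 of ring A and not the CH2 on C4) is secured by the substrate, since ring B is a silyl ether and cannot form a quinone methide, and over-oxidation of the product is limited by the single equivalent of DDQ.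

Step 11
Reactants: 14 [(2S,3R,4S)-4-hydroxy-2-(4-hydroxy-3-methoxyphenyl)-4-({3-methoxy-4-[(triisopropylsilyl)oxy]phenyl}methyl)oxolan-3-yl]methanol
Product: 15 olivil, [(2S,3R,4S)-4-hydroxy-2-(4-hydroxy-3-methoxyphenyl)-4-[(4-hydroxy-3-methoxyphenyl)methyl]oxolan-3-yl]methanol
Conditions: Bu4NF (1.1 equiv), AcOH (1.1 equiv), THF, 0 °C
Reagents that add atoms: none
Why: Fluoride cleavage of the aryl silyl ether should free the phenol of ring B, and the acetic acid buffer keeps the phenoxide concentration low so that the O1–C2 bond is not opened by base.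

Step 12
Reactants: 15 olivil
Product: 16 olivil monoacetate, [(2S,3R,4S)-4-hydroxy-2-(4-hydroxy-3-methoxyphenyl)-4-[(4-hydroxy-3-methoxyphenyl)methyl]oxolan-3-yl]methyl acetate
Conditions: Novozym 435 (immobilised Candida antarctica lipase B), vinyl acetate (5 equiv), tert-amyl alcohol–THF, 45 °C; filtration
Reagents that add atoms: vinyl acetate, CC(=O)OC=C
Why: Lipase-catalysed transesterification with an irreversible acyl donor should acetylate only the primary aliphatic hydroxyl, since phenolic and tertiary hydroxyls are not accepted by the enzyme, and the neutral medium leaves the O1–C2 bond and all three stereocentres untouched.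

**Compound list**
1 | vanillin (4-hydroxy-3-methoxybenzaldehyde) | COc1cc(C=O)ccc1O | starting material
2 | 3-methoxy-4-[(triisopropylsilyl)oxy]benzaldehyde | COc1cc(C=O)ccc1O[Si](C(C)C)(C(C)C)C(C)C | intermediate
3 | {3-methoxy-4-[(triisopropylsilyl)oxy]phenyl}methanol | COc1cc(CO)ccc1O[Si](C(C)C)(C(C)C)C(C)C | intermediate
4 | [4-(bromomethyl)-2-methoxyphenoxy]triisopropylsilane (ring B bromide) | COc1cc(CBr)ccc1O[Si](C(C)C)(C(C)C)C(C)C | intermediate
5 | diethyl (S)-malate | CCOC(=O)C[C@H](O)C(=O)OCC | starting material
6 | 1-(benzyloxy)-4-(bromomethyl)-2-methoxybenzene (ring A bromide) | COc1cc(CBr)ccc1OCc1ccccc1 | starting material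
7 | diethyl (2S,3R)-3-[4-(benzyloxy)-3-methoxybenzyl]malate | CCOC(=O)[C@@H](O)[C@@H](Cc1ccc(OCc2ccccc2)c(OC)c1)C(=O)OCC | intermediate
8 | (2S,3R)-3-[4-(benzyloxy)-3-methoxybenzyl]malic acid | OC(=O)[C@@H](O)[C@@H](Cc1ccc(OCc2ccccc2)c(OC)c1)C(=O)O | intermediate
9 | (2R)-3-[4-(benzyloxy)-3-methoxyphenyl]-2-[(2S,4S)-2-tert-butyl-5-oxo-1,3-dioxolan-4-yl]propanoic acid | CC(C)(C)[C@H]1O[C@@H]([C@@H](Cc2ccc(OCc3ccccc3)c(OC)c2)C(=O)O)C(=O)O1 | intermediate
10 | (2R)-3-[4-(benzyloxy)-3-methoxyphenyl]-2-[(2S,4S)-2-tert-butyl-4-({3-methoxy-4-[(triisopropylsilyl)oxy]phenyl}methyl)-5-oxo-1,3-dioxolan-4-yl]propanoic acid | CC(C)(C)[C@H]1O[C@@](Cc2ccc(O[Si](C(C)C)(C(C)C)C(C)C)c(OC)c2)([C@@H](Cc2ccc(OCc3ccccc3)c(OC)c2)C(=O)O)C(=O)O1 | intermediate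
11 | (2S,3S)-3-{[4-(benzyloxy)-3-methoxyphenyl]methyl}-2-({3-methoxy-4-[(triisopropylsilyl)oxy]phenyl}methyl)butane-1,2,4-triol | COc1cc(C[C@@](O)(CO)[C@H](CO)Cc2ccc(OCc3ccccc3)c(OC)c2)ccc1O[Si](C(C)C)(C(C)C)C(C)C | intermediate
12 | (2S,3S)-3-[(4-hydroxy-3-methoxyphenyl)methyl]-2-({3-methoxy-4-[(triisopropylsilyl)oxy]phenyl}methyl)butane-1,2,4-triol | COc1cc(C[C@@](O)(CO)[C@H](CO)Cc2ccc(O)c(OC)c2)ccc1O[Si](C(C)C)(C(C)C)C(C)C | intermediate
13 | p-quinone methide of 12, 4-[(2S,3S)-3,4-dihydroxy-2-(hydroxymethyl)-3-({3-methoxy-4-[(triisopropylsilyl)oxy]phenyl}methyl)butylidene]-2-methoxycyclohexa-2,5-dien-1-one (alkene geometry not defined) | COC1=CC(=C[C@@H](CO)[C@](O)(CO)Cc2ccc(O[Si](C(C)C)(C(C)C)C(C)C)c(OC)c2)C=CC1=O | intermediate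
14 | [(2S,3R,4S)-4-hydroxy-2-(4-hydroxy-3-methoxyphenyl)-4-({3-methoxy-4-[(triisopropylsilyl)oxy]phenyl}methyl)oxolan-3-yl]methanol | COc1cc(C[C@@]2(O)CO[C@H](c3ccc(O)c(OC)c3)[C@H]2CO)ccc1O[Si](C(C)C)(C(C)C)C(C)C | intermediate
15 | olivil, [(2S,3R,4S)-4-hydroxy-2-(4-hydroxy-3-methoxyphenyl)-4-[(4-hydroxy-3-methoxyphenyl)methyl]oxolan-3-yl]methanol | COc1cc(C[C@@]2(O)CO[C@H](c3ccc(O)c(OC)c3)[C@H]2CO)ccc1O | intermediate
16 | olivil monoacetate, [(2S,3R,4S)-4-hydroxy-2-(4-hydroxy-3-methoxyphenyl)-4-[(4-hydroxy-3-methoxyphenyl)methyl]oxolan-3-yl]methyl acetate | COc1cc(C[C@@]2(O)CO[C@H](c3ccc(O)c(OC)c3)[C@H]2COC(C)=O)ccc1O | target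

**Count and risks**
Total step count: 12. Longest linear sequence: 9 steps (from 5 through steps 4 to 12; the branch from vanillin through steps 1 to 3 and 7 to 12 is equally long).

Steps most likely to fail:

1. Step 10 (oxidative ring closure). The newly formed C2–H, now next to oxygen, may be oxidised further and the ring cleaved. The acidic hydroquinone may also drive a Friedel–Crafts closure of the quinone methide onto ring B, or the phenol may couple oxidatively. The fallback sets out from triol 12 and comes back at oxolane 14, with oxidation and ring closure uncoupled. DDQ (1 equiv) in methanol–dioxane would let the solvent capture the quinone methide at once as the benzylic methyl ether of triol 12 (both epimers at the benzylic carbon of ring A) F1. Isolated F1 would then be ionised with catalytic camphorsulfonic acid in CH2Cl2 at 0 °C, and the same 5-exo etherification, now an oxidant-free SN1 reaction with loss of methanol, would give 14.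

2. Step 7 (quaternary carbon next to a branched carbon). Deprotonation of the crowded dioxolanone may be slow, and the enolate may fragment with loss of pivalaldehyde before it is alkylated. The fallback sets out from bromide 4 and comes back at triol 11, with the order of the two alkylations reversed so that the quaternary carbon is made on the unbranched acid. Commercial (S)-malic acid F2 would be converted with pivalaldehyde into [(2S,4S)-2-tert-butyl-5-oxo-1,3-dioxolan-4-yl]acetic acid F3. Alkylation of F3 with 4 (LiN(SiMe3)2, 2 equiv, −78 °C) would give the quaternary acetal acid F4, and HCl in methanol would open it to dimethyl (S)-2-hydroxy-2-({3-methoxy-4-[(triisopropylsilyl)oxy]phenyl}methyl)succinate F5. Dianion alkylation of F5 with bromide 6 under Fráter–Seebach conditions would give the dibenzylated dimethyl malate F6; facial selectivity at C3 is less secure here than in step 4, so the isomers would be separated by chromatography. LiAlH4 would then reduce F6 to 11.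

3. Step 12 (enzymatic acetylation). Acyl transfer to the hindered primary hydroxyl may be slow in the enzyme pocket, or a phenol may be partly acylated. The fallback sets out from olivil 15 and comes back at target 16. Acetylation with Ac2O in pyridine at rt (the tertiary hydroxyl does not react) would give olivil triacetate F7, and selective aminolysis of the two aryl acetates with pyrrolidine (CH2Cl2, 0 °C) would leave the alkyl acetate.

**Further compounds**
F1 | step 10 | benzylic methyl ether of triol 12 (OMe on the CH of ring A, both epimers at that carbon) | COc1cc(C[C@@](O)(CO)[C@H](CO)C(OC)c2ccc(O)c(OC)c2)ccc1O[Si](C(C)C)(C(C)C)C(C)C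
F2 | step 7 | (S)-malic acid | OC(=O)C[C@H](O)C(=O)O
F3 | step 7 | [(2S,4S)-2-tert-butyl-5-oxo-1,3-dioxolan-4-yl]acetic acid | CC(C)(C)[C@H]1O[C@@H](CC(=O)O)C(=O)O1
F4 | step 7 | [(2S,4S)-2-tert-butyl-4-({3-methoxy-4-[(triisopropylsilyl)oxy]phenyl}methyl)-5-oxo-1,3-dioxolan-4-yl]acetic acid | CC(C)(C)[C@H]1O[C@@](Cc2ccc(O[Si](C(C)C)(C(C)C)C(C)C)c(OC)c2)(CC(=O)O)C(=O)O1
F5 | step 7 | dimethyl (S)-2-hydroxy-2-({3-methoxy-4-[(triisopropylsilyl)oxy]phenyl}methyl)succinate | COC(=O)C[C@@](O)(Cc1ccc(O[Si](C(C)C)(C(C)C)C(C)C)c(OC)c1)C(=O)OC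
F6 | step 7 | dimethyl (2S,3R)-3-[4-(benzyloxy)-3-methoxybenzyl]-2-({3-methoxy-4-[(triisopropylsilyl)oxy]phenyl}methyl)malate | COC(=O)[C@H](Cc1ccc(OCc2ccccc2)c(OC)c1)[C@@](O)(Cc1ccc(O[Si](C(C)C)(C(C)C)C(C)C)c(OC)c1)C(=O)OC
F7 | step 12 | olivil triacetate (primary acetate and both aryl acetates, tertiary hydroxyl free) | COc1cc(C[C@@]2(O)CO[C@H](c3ccc(OC(C)=O)c(OC)c3)[C@H]2COC(C)=O)ccc1OC(C)=O
A1 | direct plan | racemic 1-[4-(benzyloxy)-3-methoxyphenyl]prop-2-en-1-ol | COc1cc(C(O)C=C)ccc1OCc1ccccc1
A2 | direct plan | (R)-[4-(benzyloxy)-3-methoxyphenyl][(2S)-oxiran-2-yl]methanol | COc1cc([C@@H](O)[C@@H]2CO2)ccc1OCc1ccccc1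
A3 | direct plan | (2S)-2-[(R)-[4-(benzyloxy)-3-methoxyphenyl]({3-[4-(benzyloxy)-3-methoxyphenyl]prop-2-yn-1-yl}oxy)methyl]oxirane | COc1cc(C#CCO[C@H](c2ccc(OCc3ccccc3)c(OC)c2)[C@@H]2CO2)ccc1OCc1ccccc1
A4 | direct plan | [(2S,3R,4E)-2-[4-(benzyloxy)-3-methoxyphenyl]-4-{[4-(benzyloxy)-3-methoxyphenyl]methylidene}oxolan-3-yl]methanol | COc1cc(/C=C2/CO[C@H](c3ccc(OCc4ccccc4)c(OC)c3)[C@H]2CO)ccc1OCc1ccccc1
A5 | direct plan | (2S,3R,4S)-2-[4-(benzyloxy)-3-methoxyphenyl]-4-{(S)-[4-(benzyloxy)-3-methoxyphenyl](hydroxy)methyl}-3-(hydroxymethyl)oxolan-4-ol | COc1cc([C@H](O)[C@@]2(O)CO[C@H](c3ccc(OCc4ccccc4)c(OC)c3)[C@H]2CO)ccc1OCc1ccccc1
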